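All runs come from a simulation for an exercise, and the scatter is random.

Holding the flask until 3.0 d pays only if its chains reach 200 units, so the chain length has to be reckoned before the decision.

in all of them: X 0.21 M (fed, over 2.5 d)
- south-east: Q 0.42 mM; run made earlier; the fed solution adds 0.10 times the starting volume
- south: Q 0.63 mM; run made earlier; the fed solution adds 0.10 times the starting volume
- flask: Q 0.84 mM; the fed solution adds 0.10 times the starting volume; time 3.0 d

| run | time / d | L / % | X / % |
|---|---|---|---|
| south-east | 0.125 | 2 | 7 |
| south-east | 0.333 | 0 | 11 |
| south-east | 0.625 | 2 | 24 |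
| south-east | 1.04 | 2 | 38 |
| south-east | 1.67 | 8 | 61 |
| south-east | 2.08 | 19 | 67 |
| south-east | 2.50 | 28 | 71 |
| south | 0.333 | 0 | 16 |
| south | 0.625 | 0 | 22 |
| south | 1.04 | 6 | 38 |
| south | 1.25 | 3 | 45 |
| south | 1.67 | 14 | 55 |
| south | 2.08 | 25 | 59 |
| south | 2.50 | 41 | 63 |

(standard deviation of a reading: 1.5 percentage points)

1. whether the average number of monomer units in a chain (chains begun, living or dead) reaches 200 by 3.0 d (no / yes)
2. average number of monomer units in a chain (chains begun, living or dead) at 3.0 d

- every charge counts on the volume at the start, and the solution that is fed holds the whole dose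
- the average divides the monomer in chains by the number of chains begun, living and dead together
- the earlier runs do not show the number of chains; that part of a forecast is a guess
- percentages count the whole charge, also what has not yet gone in

Follow one Q: it may begin a chain, or it may be lost on another path. The reckoning rests on R = 250, the units of X charged per Q charged. The average length is then R·f/s, where f is the share of the X charge in L and s is the share of Q that began a chain (the initiator efficiency).

R comes straight from the charges. An error in f passes in proportion into the length, and f has to be carried over to another Q and another time: in the south run, L climbs from 25% at 2.08 d to 41% at 2.50 d. At 2.50 d, L stands at 28% in the south-east run and 41% in the south run, a ratio of 1.46 against 1.50 in Q. Scaling by Q, my own reckoning puts f for the flask at about 54.7% at 2.50 d, and I use that figure for 3.0 d as well, as a rough value.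

The length goes inversely with the share s, and the earlier runs do not show the number of chains. With this f, s = 1 gives a length of 137, and 200 needs s below 68.3%. Guessing s = 0.5, I commit to about 273 and "yes".

The forecast says yes and 350, which is longer than mine; for 3.0 d it reckons “about 0.137 M of monomer in chains”, where my f gives 0.115 M.

The flask gives 260 at 3.0 d, so the answer is yes.

    X + Q → G + L (k = 1.30 × 10⁻⁴ L mol⁻¹ s⁻¹)
    X + G → L + G, rate k2*[G]*[X] (k = 0.0270 L mol⁻¹ s⁻¹)
    L + G → X + G, rate k3*[G] as long as [L] is above zero (k = 9.20 × 10⁻⁴ s⁻¹)
    X + Q → Z (k = 1.10 × 10⁻⁵ L mol⁻¹ s⁻¹)
    Q → J (k = 4.10 × 10⁻⁶ s⁻¹)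

The length reaches 200 at 2.50 d. At 3.00 d, L stands at 59.5%, so R·f divided by the length gives s = 57.2%, while J stands at 2.73 × 10⁻⁴ M.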